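| setting | Thursday's | Saturday's | summer | dawn | spring | dusk | midnight |
|---|---|---|---|---|---|---|---|
| J | 4.1 mM (fed, over 25 min) | 62 mM (fed, over 25 min) | 5.0 mM (fed, over 25 min) | 10 mM (fed, over 25 min) | 20 mM (fed, over 25 min) | 40 mM (fed, over 25 min) | 80 mM (fed, over 25 min) |
| L | 1 µM | 1 µM | 1.0 µM | 1.0 µM | 1.0 µM | 1.0 µM | 1.0 µM |
| remark | run made earlier; the fed solution adds 1.0 times the starting volume | run made earlier; the fed solution adds 1.0 times the starting volume | the fed solution adds 1.0 times the starting volume | the fed solution adds 1.0 times the starting volume | the fed solution adds 1.0 times the starting volume | the fed solution adds 1.0 times the starting volume | the fed solution adds 1.0 times the starting volume |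
| time |  |  | 40 h | 40 h | 40 h | 40 h | 40 h |

- Thursday's (time / h: Z / %): 2.50: 100; 5.00: 102; 12.0: 100; 30.0: 99
- Saturday's (time / h: Z / %): 4.00: 16; 10.0: 12; 20.0: 17; 30.0: 12

(standard deviation of a reading: 1.5 percentage points)

- amounts are per litre of the starting volume; all of the dose is in the solution fed
- the analysis behind the earlier runs scatters by 1.5 percentage points, standard deviation
- "hardly changes" means that all values lie within two and a half points (for a concentration: within two and a half percent of the largest)

- [Z] at the end for summer, dawn, spring, dusk, midnight, in this order
- the shape of the row from first to last (hardly changes / falls all the way / falls, then rises / rises, then falls / rises all the way)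

At 4.00 h Saturday's flask read 16% Z and at 30.0 h it read 12%; its readings showed no trend that stood clear of the scatter of 1.5 percentage points, so they could not tell me when it stopped. I kept the books on that charge of J. The mean of the readings put 14.3% of the charge into Z. With L charged at 1 µM, J bound to L could stand for at most 0.00161% of the charge, so the remaining 85.7% had to be unconverted J.

Z made over L charged came to 8840: this is the turnover capacity, or total turnover number, the moles of Z that a mole of L pays for before it stops. Time has dropped out of it. Thursday's flask converted its charge with 4100 turnovers, fewer than that capacity, so it showed no stop.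

But the capacity was one reading at one charge, and I assumed it held for each asked flask. Capacity times L over J charged gives the fraction of the charge that can be paid for. In summer that was 177%, more than the charge, so I booked the whole charge to Z. It was 88.4% in dawn, 44.2% in spring, 22.1% in dusk and 11.0% in midnight, with the balance staying J. The feed adds 1.0 of the starting volume, so the capped flasks should each hold 4.42 mM of Z.

The forecast, reading that “the enzyme dies after a fixed capacity”, gave 2.5 mM for summer and 4.4 mM for dawn, spring, dusk and midnight, with the shape rises all the way.

The flasks gave 2.50 mM, 5.00 mM, 10.0 mM, 8.27 mM and 3.72 mM, so the shape was rises, then falls, turning at 31 mM of J. Read back from Z, the capacity was 16500 in dusk and 7440 in midnight, against 8840 from Saturday's flask.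

    J + L → Z + L, rate k1*[J]*[L]/(1 + ([J]/Km1)) (0.510 mM, k = 1.10 × 10⁷ M⁻¹ h⁻¹)
    J + L → G (k = 22.0 M⁻¹ h⁻¹)

Dividing the rate to Z by the rate to G cancels L and time and leaves a selectivity factor, the moles of Z paid per mole of L lost, which falls as J stands higher. With the J left at the end, it stood at 20800 in dusk and at 6930 in midnight, lower than in dusk.

(The readings were generated by integration from invented constants; noise was put on by code.)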